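Readings and results were generated by integration from invented constants, noise included.

The ratio [open intermediate]/[substrate] starts at zero, and as a first guess I put it at the symmetric value 1 once the substrate has opened; this guess only serves to read the alpha run, while what is asked is the final open intermediate in each flask.

| setting | alpha | epsilon | Sunday's | Monday's | Tuesday's |
|---|---|---|---|---|---|
| substrate | 0.28 M | 0.44 M | 0.20 M | 0.20 M | 0.20 M |
| reagent | 1.2 equiv | 1.2 equiv | 1.20 equiv | 1.20 equiv | 1.20 equiv |
| free catalyst | 1.1 mol% | 1.1 mol% | 1.1 mol% | 1.1 mol% | 1.1 mol% |
| temperature | −5 °C | 17 °C | 5 °C | −15 °C | 25 °C |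
| remark | run made earlier | run made earlier |  |  |  |
| time |  |  | 2.5 min | 2.5 min | 2.5 min |

alpha run (percent of the substrate charged)

| time / min | open intermediate / % | target / % |
|---|---|---|
| 0.500 | 31.6 | 2.2 |
| 1.00 | 40.2 | 2.9 |
| 1.33 | 41.4 | 6.7 |
| 2.00 | 43.6 | 9.1 |
| 2.50 | 40.7 | 10.5 |

epsilon run (percent of the substrate charged)

| time / s | open intermediate / % | target / % |
|---|---|---|
| 12.0 | 48.9 | 3.2 |
| 20.0 | 50.4 | 9.1 |
| 30.0 | 47.8 | 10.8 |
| 40.0 | 42.9 | 15.7 |
| 50.0 | 36.9 | 17.8 |

(readings scatter by 1 percentage point)

- what may be going on: substrate + free catalyst <-> free catalyst + open intermediate; free catalyst + open intermediate <-> catalyst intermediate; reagent + catalyst intermediate -> free catalyst + target; open intermediate -> side product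

- the flask with the highest amount of open intermediate, in percent of the substrate charged ("all alike" if they lie within 1.5 percentage points) (Sunday's / Monday's / Tuesday's / all alike)
- final open intermediate, as a percentage of the substrate charged, in Sunday's
- final open intermediate, as a percentage of the substrate charged, in Monday's
- final open intermediate, as a percentage of the substrate charged, in Tuesday's

Side product is unread, so you get it from the balance. If the alpha run ended symmetric, its missing share is 8.10%. Dividing by its open intermediate gives a drain number of 0.199. This is an upper estimate, since unopened substrate would count as loss.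

In the epsilon run, the reading at 20.0 s gives the open share of the unconverted charge, f = 0.554, taking side product there as nil. The reading at 50.0 s then implies 15.6% of side product. Scaled to 2.5 min, that gives 1.79.

These are values of N, the drain number: the first-order loss constant of the open intermediate times the 2.5 min of the flask. I let ln N run linearly with temperature, which gives 0.540 for Sunday's, 0.0733 for Monday's and 3.99 for Tuesday's.

A fully opened flask, with target neglected, holds f·exp(−fN) as open intermediate: 41.1% for Sunday's, 53.2% for Monday's and 6.08% for Tuesday's.

One number is not enough, though. Monday's is colder than the alpha run and has less catalyst per litre, and the alpha run read 40.7% at 2.50 min, so I expect Monday's to stay below its opened level at 2.5 min. I put Sunday's first, narrowly.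

The forecast says Sunday's, with 38%, 36% and 12%, and of Monday's: “losses are small, but opening is incomplete at 2.5 min”.

The flasks end at 42.0% for Sunday's, 34.6% for Monday's and 7.14% for Tuesday's, so Sunday's holds the most.

    substrate + free catalyst ⇌ free catalyst + open intermediate (K = 2.20, k = 51.0 L mol⁻¹ s⁻¹, Ea = 45.0 kJ mol⁻¹, ΔH = 13.0 kJ mol⁻¹)
    free catalyst + open intermediate ⇌ catalyst intermediate (K = 1.80 L mol⁻¹, k = 12.0 L mol⁻¹ s⁻¹, Ea = 47.0 kJ mol⁻¹, ΔH = −75.0 kJ mol⁻¹)
    reagent + catalyst intermediate → free catalyst + target (k = 3.70 L mol⁻¹ s⁻¹, Ea = 46.0 kJ mol⁻¹)
    open intermediate → side product (k = 0.0210 s⁻¹, Ea = 82.0 kJ mol⁻¹)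
    (constants at 25 °C)

Monday's still has 61.9% as substrate, and at 2.50 min it makes open intermediate 3.35 times faster than it uses it up. Now take a flask like Monday's kept at 0 °C. Its drain number is 0.328, and its opened level is 46.2%. It ends with 44.0% open intermediate, 10.0% target and 5.74% side product.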